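## The problem

Conneotricone (17) is a depsidone. Ring A (a benzene carrying methyl, hydroxyl and carboxyl groups) and ring B (a 7-hydroxyphthalide carrying a hydroxymethyl group) are joined twice, by an aryl ester and by a diaryl ether, so that a seven-membered dioxepinone ring lies between them. The molecule has no stereocentre. The difficulty is regiochemical: eleven of the twelve benzenoid carbons are substituted, and the ester and ether bridges must be placed in one orientation only. The bridging ester is an activated aryl ester and the phthalide is a second lactone, so hydroxide, alkoxides and amines are excluded once the rings are joined. The hydroxymethyl group sits between two ring oxygens and can ionise to an ortho-quinone methide under forcing acid or base. The salicylic-type acid of ring A decarboxylates on heating, so the last unmasking must be mild and free of nucleophiles. The feature that opens a short route is the position of the ether oxygen: it is bonded to C-4 of the phthalide (ring B), which is para to the 7-hydroxyl and, in the corresponding depside, is the only C–H carbon of ring B. The ring A hydroxyl ortho to the ester carbonyl is held within reach of that carbon.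

## Retrosynthesis

**17 to 16.** No skeletal bond is cut. The ring A acid is masked as a tert-butyl ester and the hydroxymethyl group as a tert-butyldimethylsilyl ether in 16. Both fall to aqueous trifluoroacetic acid in one operation, without base or nucleophile. A benzyl ester would be easier to carry through ring A chemistry but would cost a second deprotection step.

**16 to 15.** The bond cut is the aryl ether C–O bond between C-4 of the phthalide and the ring A oxygen. The other way to open the seven-membered ring, at the ester, leads back to a diaryl ether that must be made by Ullmann or SNAr coupling of two fully substituted partners and needs a halogen on one of them. Cutting the ether instead leaves depside 15, which has one ring fewer and needs only a C–H bond at the reacting carbon. The forward reaction must oxidise ring B rather than ring A, deliver the oxygen to C-4, and stop before the more electron-rich product is oxidised further.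

**15 to 5 and 14.** The depside ester is cut to give acid 5 and phenol 14, two benzenoid halves of similar size. The forward esterification must acylate the 5-hydroxyl of 14 and not its 7-hydroxyl or the hydroxyls of 5. The 5-hydroxyl is para to the lactone carbonyl, acidic and not chelated, whereas every other phenol is hydrogen-bonded to a neighbouring carbonyl.

**5 to 4, 2 and 1.** The acid carbon of 5 comes from a formyl group (4) by oxidation, and the formyl group from electrophilic substitution of ester 2. Because 2 is symmetric, only one monoaldehyde is possible, which is why the carboxyl between the hydroxyls is installed and protected first. Ester 2 comes from 2,6-dihydroxy-4-methylbenzoic acid (1).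

**14 to 12, 11 and 10.** These are functional-group changes on a complete carbon skeleton. The silyl ether 14 comes from triol 12, the hydroxymethyl group from aldehyde 11, and the free phenols from dimethyl ether 10. The carbon between the two ring oxygens is carried as an aldehyde through the demethylation because a benzylic ether would not survive BBr3.

**10 to 9, 8 and 6.** The lactone carbonyl (C-1 to C-7a bond) is cut to aryl bromide 9 and carbon monoxide. The bromide comes from aldehyde 8 by bromination at either of two equivalent positions. The formyl carbon of 8 is cut back to 3,5-dimethoxybenzyl alcohol (6) by metalation between the two methoxy groups. This order places the carbon between the oxygens unambiguously; formylation of a 5,7-dihydroxyphthalide would have to choose between C-6 and C-4.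

## Roads not taken

**Alternative 1:** Here ring B itself is cut, into a four-carbon unit and a two-carbon unit. Irradiation of diazo ketoester A2 would trigger a Wolff rearrangement to a vinylketene, which adds siloxyalkyne A3. Ring opening of the resulting cyclobutenone and six-electron electrocyclisation would give the hexasubstituted phenol A1. The merit is real: all six substituents of ring B are placed in one step by the polarity of the ynol ether, and the three ring oxygens emerge differentiated (free hydroxyl, benzyl ether, silyl ether). In that respect it is better than the chosen plan, which separates the two phenols of 14 only by their acidity and chelation. Against this, A2 and A3 are sensitive compounds that each take several steps to make. A1 still has to be turned into a phthalide and, above all, joined to ring A through both the ether and the ester. The key step therefore spends its effort on a ring that the chosen plan obtains from an inexpensive benzyl alcohol in six routine steps, and leaves the seven-membered ring unsolved.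

**Alternative 2:** Ring A and the dioxepinone would be formed together. In precursor A5, ring B carries a 1-aryloxy-3-silyloxydiene on one oxygen and a but-2-ynoate on the neighbouring oxygen. Intramolecular Diels–Alder reaction and loss of hydrogen would give the protected depsidone A4. The diaryl ether oxygen is in place before the key step, so no question of oxidative chemoselectivity arises. The polarity of diene and ynoate matches the required substitution of ring A, and two rings form at once; on these points the idea is stronger than an oxidative coupling. Its weak points lie in A5. It needs a ring B with two adjacent, differently acylated and vinylated oxygens, which is a more oxidised and more crowded ring than 14. Its cross-conjugated diene with an ester at C-2 is hydrolytically fragile. Its ester tether prefers the extended conformation that keeps diene and alkyne apart. The chosen plan sets against it a precursor (15) made by one esterification of two stable halves and a key step that introduces the last ring B oxygen by C–H functionalisation.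

**Alternative 3:** The phthalide would be closed last. The depsidone benzoic acid A7 would undergo Pd(OAc)2-catalysed ortho C–H activation with dibromomethane, forming the aryl–CH2 and CH2–O bonds to give A6. The only C–H of ring B is the one required and the carboxylate directs the metal to it. One step for the lactone is at least as short as the bromination and carbonylation used here. The drawbacks are that A7 already contains the complete seven-membered ring, so the central problem is deferred to another method. The hot, basic conditions of the methylenation threaten the bridging aryl ester. The C–H bond to be palladated is flanked by the aryloxy bridge. The methyl ethers and the acetate of A6 would have to be removed at the end with boron halides and base, reagents that the ester bridge and the benzylic oxygen do not tolerate. The chosen plan builds the lactone at the start, where nothing is sensitive, and ends with an acid-only deprotection.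

Key step: step 11

Remark: 2,6-dihydroxy-4-methylbenzoic acid (1) is taken as a catalogue compound; if it had to be made, Kolbe–Schmitt carboxylation of orcinol would be the way.

## Route

Step 1
Reactants: 1 2,6-dihydroxy-4-methylbenzoic acid
Product: 2 tert-butyl 2,6-dihydroxy-4-methylbenzoate
Conditions: tert-butyl 2,2,2-trichloroacetimidate (2 equiv), THF–cyclohexane, rt
Reagents that add atoms: tert-butyl 2,2,2-trichloroacetimidate, CC(C)(C)OC(=N)C(Cl)(Cl)Cl
Why: Alkylative esterification with a trichloroacetimidate; the strongly acidic 2,6-dihydroxybenzoic acid protonates the imidate and its carboxylate captures the tert-butyl cation, so the hindered, chelated carbonyl is not attacked, no heating (decarboxylation) is needed, and the chelated phenols are not alkylated without a Lewis acid.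

Step 2
Reactants: 2 tert-butyl 2,6-dihydroxy-4-methylbenzoate
Product: 4 tert-butyl 3-formyl-2,6-dihydroxy-4-methylbenzoate, via aryl iminium chloride 3 (not isolated)
Conditions: POCl3, DMF, MeCN, 0 °C to rt; then aq NaOAc, rt
Reagents that add atoms: N,N-dimethylformamide, CN(C)C=O; water, O
Why: Vilsmeier–Haack formylation; C-3 and C-5 of 2 are equivalent and each is ortho to one hydroxyl and para to the other, so only one monoaldehyde can form and the new formyl group deactivates the ring to a second attack; the chloroiminium salt needs no added protic or Lewis acid and is hydrolysed in acetate buffer, under which the tert-butyl ester should persist.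

Step 3
Reactants: 4 tert-butyl 3-formyl-2,6-dihydroxy-4-methylbenzoate
Product: 5 3-(tert-butoxycarbonyl)-2,4-dihydroxy-6-methylbenzoic acid
Conditions: NaClO2, NaH2PO4, 2-methylbut-2-ene, t-BuOH–THF–H2O, 0 °C to rt
Reagents that add atoms: sodium chlorite, [Na+].[O-]Cl=O
Why: Pinnick oxidation; chlorous acid converts the aldehyde to the acid near pH 4, where the tert-butyl ester is stable, and the alkene removes hypochlorous acid before it can chlorinate the one remaining ring C–H.

Step 4
Reactants: 6 3,5-dimethoxybenzyl alcohol
Product: 8 4-(hydroxymethyl)-2,6-dimethoxybenzaldehyde, via dilithio species 7 (not isolated)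
Conditions: n-BuLi (2.2 equiv), THF, 0 °C to rt; DMF, 0 °C; aq NH4Cl
Reagents that add atoms: N,N-dimethylformamide, CN(C)C=O
Why: Directed ortho-metalation followed by formylation of the aryllithium; after the hydroxyl is deprotonated, the second equivalent of base should remove the proton at C-4, which is flanked and acidified by both methoxy groups, and DMF converts the aryllithium into the aldehyde.

Step 5
Reactants: 8 4-(hydroxymethyl)-2,6-dimethoxybenzaldehyde
Product: 9 3-bromo-4-(hydroxymethyl)-2,6-dimethoxybenzaldehyde
Conditions: NBS (1.05 equiv), MeCN, 0 °C to rt
Reagents that add atoms: N-bromosuccinimide, O=C1CCC(=O)N1Br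
Why: Electrophilic aromatic bromination; the two free ring positions of 8 are equivalent, each ortho to one methoxy group, para to the other and meta to the formyl group, and the aldehyde lowers the ring reactivity enough for monobromination to stop.

Step 6
Reactants: 9 3-bromo-4-(hydroxymethyl)-2,6-dimethoxybenzaldehyde
Product: 10 5,7-dimethoxy-1-oxo-1,3-dihydro-2-benzofuran-6-carbaldehyde
Conditions: Pd(OAc)2 (5 mol %), Xantphos (5 mol %), CO (1 atm), Et3N, toluene, 90 °C
Reagents that add atoms: carbon monoxide, [C-]#[O+]
Why: Palladium-catalysed carbonylative lactonisation of a 2-bromobenzyl alcohol; zerovalent palladium adds to the C–Br bond, CO inserts, and the divalent acylpalladium is captured by the neighbouring hydroxyl to close the five-membered lactone, a process that tolerates aryl aldehydes.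

Step 7
Reactants: 10 5,7-dimethoxy-1-oxo-1,3-dihydro-2-benzofuran-6-carbaldehyde
Product: 11 5,7-dihydroxy-1-oxo-1,3-dihydro-2-benzofuran-6-carbaldehyde
Conditions: BBr3 (4 equiv), CH2Cl2, −78 °C to rt; then H2O
Reagents that add atoms: none
Why: Lewis-acid cleavage of aryl methyl ethers; both methoxy groups are ortho to the formyl group (one also to the lactone carbonyl), so boron chelation assists dealkylation, and phthalide lactones and aryl aldehydes withstand BBr3.

Step 8
Reactants: 11 5,7-dihydroxy-1-oxo-1,3-dihydro-2-benzofuran-6-carbaldehyde
Product: 12 5,7-dihydroxy-6-(hydroxymethyl)-2-benzofuran-1(3H)-one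
Conditions: NaBH4 (1.5 equiv), THF–MeOH, 0 °C; then pH 5 acetate buffer
Reagents that add atoms: none
Why: Chemoselective borohydride reduction of an aldehyde beside a lactone; at 0 °C the phthalide carbonyl is not reduced, and because the 5-phenoxide is conjugated with the lactone carbonyl the product should resist ionisation to a quinone methide and over-reduction to a methyl group; 12 is taken on crude at once.

Step 9
Reactants: 12 5,7-dihydroxy-6-(hydroxymethyl)-2-benzofuran-1(3H)-one
Product: 14 6-({[tert-butyl(dimethyl)silyl]oxy}methyl)-5,7-dihydroxy-2-benzofuran-1(3H)-one, via tris-silyl ether 13 (not isolated)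
Conditions: TBSCl (3.5 equiv), imidazole, DMF, rt; then MeOH, K2CO3, 0 °C
Reagents that add atoms: tert-butyl(chloro)dimethylsilane, CC(C)(C)[Si](C)(C)Cl
Why: Exhaustive silylation followed by selective methanolysis of aryl silyl ethers; silyl ethers of acidic phenols are cleaved by K2CO3 in methanol at 0 °C whereas a primary alkyl silyl ether is not, and any oxygen-to-oxygen silyl migration runs toward the alkyl oxygen because the phenoxide is the more stable anion.

Step 10
Reactants: 5 3-(tert-butoxycarbonyl)-2,4-dihydroxy-6-methylbenzoic acid; 14 6-({[tert-butyl(dimethyl)silyl]oxy}methyl)-5,7-dihydroxy-2-benzofuran-1(3H)-one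
Product: 15 tert-butyl 3-{[6-({[tert-butyl(dimethyl)silyl]oxy}methyl)-7-hydroxy-1-oxo-1,3-dihydro-2-benzofuran-5-yl]oxycarbonyl}-2,6-dihydroxy-4-methylbenzoate (the depside)
Conditions: DCC, DMAP (0.1 equiv), CH2Cl2, 0 °C to rt
Reagents that add atoms: none
Why: Steglich (carbodiimide) esterification, the customary way to depsides; the 5-hydroxyl of 14 is para to the lactone carbonyl, acidic and not chelated, whereas its 7-hydroxyl and both hydroxyls of 5 are hydrogen-bonded to neighbouring carbonyl groups and flanked by substituents, so acylation should occur at O-5 only.

Step 11
Reactants: 15 the depside (tert-butyl ester, silyl ether)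
Product: 16 conneotricone tert-butyl ester tert-butyldimethylsilyl ether (the depsidone with ring A CO2t-Bu and ring B CH2OTBS)
Conditions: undivided cell, boron-doped diamond anode, Pt cathode, Bu4NPF6 (0.1 M), (CF3)2CHOH, 5 mM, constant current 2 mA cm−2, 2.1 F mol−1, rt
Reagents that add atoms: none
Why: Two one-electron transfers and loss of a proton at the anode convert the ring B phenol (7-hydroxyl of the phthalide) into a phenoxonium ion, which the fluorinated alcohol stabilises but, being a very poor nucleophile, does not trap. The closest known reaction types are the oxidative cyclisation of depsides to depsidones with chemical one-electron oxidants and the anodic dehydrogenative C–O coupling of phenols in fluorinated alcohols. The ring A hydroxyl ortho to the depside carbonyl adds to C-4 of the phthalide, para to the oxidised oxygen, and closes the seven-membered ring by oxygen attack on an sp2 carbon (7-exo-trig with respect to the C3a=C4 bond of the quinoid cation); loss of the C-4 proton from the resulting cyclohexadienone restores ring B, and the protons are reduced to hydrogen at the cathode, so no acid accumulates to endanger the silyl ether or the tert-butyl ester. No stereocentre is formed. The step needs oxidation of ring B in preference to ring A: each ring A hydroxyl is chelated and conjugated with two ester carbonyls (ortho and ortho, or ortho and para), whereas the ring B hydroxyl is conjugated with one, on a ring that also carries two alkyl groups and an acyloxy group, so ring B should have the lower oxidation potential. It also needs attack at one carbon only: C-4 is the sole unsubstituted carbon of ring B, both ortho positions of the phenol are blocked by the lactone and by CH2OTBS, and of the two ring A hydroxyls only the one ortho to the ester carbonyl can reach. Since 16 is a para-aryloxyphenol and easier to oxidise than 15, the charge is limited to about two faradays per mole at low current density and high dilution, and unreacted 15 is recycled.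

Step 12
Reactants: 16 conneotricone tert-butyl ester tert-butyldimethylsilyl ether
Product: 17 conneotricone
Conditions: CF3CO2H–CH2Cl2–H2O (10:10:1), 0 °C to rt
Reagents that add atoms: none
Why: Acidolysis; the tert-butyl ester is cleaved by alkyl–oxygen fission with loss of 2-methylpropene and the primary silyl ether is hydrolysed, while the aryl ester and the phthalide are stable to acid and the electron-poor ring B (lactone carbonyl, acyloxy group) disfavours ionisation of the freed benzylic alcohol; any trifluoroacetate ester formed is solvolysed during aqueous work-up.

## Compound list

1 | 2,6-dihydroxy-4-methylbenzoic acid | Cc1cc(O)c(C(=O)O)c(O)c1 | starting material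
2 | tert-butyl 2,6-dihydroxy-4-methylbenzoate | Cc1cc(O)c(C(=O)OC(C)(C)C)c(O)c1 | intermediate
3 | {[3-(tert-butoxycarbonyl)-2,4-dihydroxy-6-methylphenyl]methylidene}dimethylammonium chloride (not isolated) | C[N+](C)=Cc1c(C)cc(O)c(C(=O)OC(C)(C)C)c1O.[Cl-] | intermediate
4 | tert-butyl 3-formyl-2,6-dihydroxy-4-methylbenzoate | Cc1cc(O)c(C(=O)OC(C)(C)C)c(O)c1C=O | intermediate
5 | 3-(tert-butoxycarbonyl)-2,4-dihydroxy-6-methylbenzoic acid | Cc1cc(O)c(C(=O)OC(C)(C)C)c(O)c1C(=O)O | intermediate
6 | 3,5-dimethoxybenzyl alcohol | COc1cc(CO)cc(OC)c1 | starting material
7 | lithium (4-lithio-3,5-dimethoxyphenyl)methanolate (not isolated) | COc1cc(CO[Li])cc(OC)c1[Li] | intermediate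
8 | 4-(hydroxymethyl)-2,6-dimethoxybenzaldehyde | COc1cc(CO)cc(OC)c1C=O | intermediate
9 | 3-bromo-4-(hydroxymethyl)-2,6-dimethoxybenzaldehyde | COc1cc(CO)c(Br)c(OC)c1C=O | intermediate
10 | 5,7-dimethoxy-1-oxo-1,3-dihydro-2-benzofuran-6-carbaldehyde | COc1cc2COC(=O)c2c(OC)c1C=O | intermediate
11 | 5,7-dihydroxy-1-oxo-1,3-dihydro-2-benzofuran-6-carbaldehyde | O=Cc1c(O)cc2COC(=O)c2c1O | intermediate
12 | 5,7-dihydroxy-6-(hydroxymethyl)-2-benzofuran-1(3H)-one | OCc1c(O)cc2COC(=O)c2c1O | intermediate
13 | 5,7-bis{[tert-butyl(dimethyl)silyl]oxy}-6-({[tert-butyl(dimethyl)silyl]oxy}methyl)-2-benzofuran-1(3H)-one (not isolated) | CC(C)(C)[Si](C)(C)OCc1c(O[Si](C)(C)C(C)(C)C)cc2COC(=O)c2c1O[Si](C)(C)C(C)(C)C | intermediate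
14 | 6-({[tert-butyl(dimethyl)silyl]oxy}methyl)-5,7-dihydroxy-2-benzofuran-1(3H)-one | CC(C)(C)[Si](C)(C)OCc1c(O)cc2COC(=O)c2c1O | intermediate
15 | tert-butyl 3-{[6-({[tert-butyl(dimethyl)silyl]oxy}methyl)-7-hydroxy-1-oxo-1,3-dihydro-2-benzofuran-5-yl]oxycarbonyl}-2,6-dihydroxy-4-methylbenzoate (depside) | Cc1cc(O)c(C(=O)OC(C)(C)C)c(O)c1C(=O)Oc1cc2COC(=O)c2c(O)c1CO[Si](C)(C)C(C)(C)C | intermediate
16 | conneotricone tert-butyl ester tert-butyldimethylsilyl ether (depsidone) | Cc1cc(O)c(C(=O)OC(C)(C)C)c2c1C(=O)Oc1c(CO[Si](C)(C)C(C)(C)C)c(O)c3c(c1O2)COC3=O | intermediate
17 | conneotricone | Cc1cc(O)c(C(=O)O)c2c1C(=O)Oc1c(CO)c(O)c3c(c1O2)COC3=O | target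

## Step count and risks

Total: 12 steps. Longest linear sequence: 9 steps (6 to 17, steps 4 to 12). The ring A branch (1 to 5) is 3 steps and joins at step 10.

**Step 11 (key step).** The most likely failure is further oxidation of 16, which as a para-aryloxyphenol gives up electrons more readily than 15; this would lead to quinone formation and opening of the new ether. Competing oxidation of ring A and intermolecular coupling are the next concerns. The fallback sets out from 14 and returns at 16, replacing the oxidative C–H coupling by a copper-catalysed C–O coupling of an aryl bromide. Bromination of 14 with NBS at its only free ring position should give 4-bromo-6-({[tert-butyl(dimethyl)silyl]oxy}methyl)-5,7-dihydroxy-2-benzofuran-1(3H)-one F1. Carbodiimide esterification with 5 as in step 10 would give the bromo depside F2. Intramolecular Ullmann etherification (CuI, picolinic acid, Cs2CO3, DMSO, 80 °C) would then close the seven-membered ring to 16.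

**Step 10.** The hindered acid 5 may rearrange to the N-acylurea or acylate its own phenols faster than it meets the hindered 5-hydroxyl of 14. The fallback sets out from 4 and returns at 15, removing the free phenols from the acid partner. Benzylation of 4 (benzyl bromide, K2CO3, DMF) should give tert-butyl 2,6-bis(benzyloxy)-3-formyl-4-methylbenzoate F3. Pinnick oxidation would give 2,4-bis(benzyloxy)-3-(tert-butoxycarbonyl)-6-methylbenzoic acid F4. Carbodiimide esterification with 14 would give the dibenzyl depside F5, and hydrogenolysis (H2, Pd/C, ethyl acetate) would free both phenols to give 15.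

**Step 12.** Ionisation of the freed hydroxymethyl group in strong acid could lead to benzylic cation chemistry and self-condensation, with loss of material. The fallback sets out from 16 and returns at 17, separating the two deprotections so that the alcohol never meets strong acid. Trimethylsilyl triflate with 2,6-lutidine in CH2Cl2 converts the tert-butyl ester into a silyl ester that hydrolyses on work-up to conneotricone tert-butyldimethylsilyl ether F6. HF·pyridine in THF then removes the silyl ether.

**Step 4.** Lithiation could occur ortho to the lithium alkoxide (C-2) in competition with the position between the methoxy groups, giving a regioisomeric aldehyde. The fallback sets out from 6 and returns at 11, reversing the order in which the two carbons are introduced. Bromination of 6 with NBS gives 2-bromo-3,5-dimethoxybenzyl alcohol F7. Halogen–lithium exchange with n-BuLi and carboxylation with CO2 give 5,7-dimethoxy-2-benzofuran-1(3H)-one F8. BBr3 gives 5,7-dihydroxy-2-benzofuran-1(3H)-one F9. Duff formylation (hexamethylenetetramine, trifluoroacetic acid, then aqueous acid) should then place the aldehyde between the two hydroxyls, as it does in chelated resorcinol ketones, to give 11.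

**Step 2.** Acid set free during the formylation could remove the tert-butyl group, after which the 2,6-dihydroxybenzoic acid would lose carbon dioxide. The fallback sets out from 2 and returns at 4 by a base-mediated reaction: Casnati–Skattebøl ortho-formylation (MgCl2, Et3N, paraformaldehyde, MeCN, reflux), in which the magnesium phenoxide adds to formaldehyde and a second formaldehyde oxidises the benzylic alkoxide to the aldehyde. No new compound is involved.

## Further compounds

F1 | step 11 | 4-bromo-6-({[tert-butyl(dimethyl)silyl]oxy}methyl)-5,7-dihydroxy-2-benzofuran-1(3H)-one | CC(C)(C)[Si](C)(C)OCc1c(O)c(Br)c2COC(=O)c2c1O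
F2 | step 11 | tert-butyl 3-{[4-bromo-6-({[tert-butyl(dimethyl)silyl]oxy}methyl)-7-hydroxy-1-oxo-1,3-dihydro-2-benzofuran-5-yl]oxycarbonyl}-2,6-dihydroxy-4-methylbenzoate | Cc1cc(O)c(C(=O)OC(C)(C)C)c(O)c1C(=O)Oc1c(Br)c2COC(=O)c2c(O)c1CO[Si](C)(C)C(C)(C)C
F3 | step 10 | tert-butyl 2,6-bis(benzyloxy)-3-formyl-4-methylbenzoate | Cc1cc(OCc2ccccc2)c(C(=O)OC(C)(C)C)c(OCc2ccccc2)c1C=O
F4 | step 10 | 2,4-bis(benzyloxy)-3-(tert-butoxycarbonyl)-6-methylbenzoic acid | Cc1cc(OCc2ccccc2)c(C(=O)OC(C)(C)C)c(OCc2ccccc2)c1C(=O)O
F5 | step 10 | tert-butyl 2,6-bis(benzyloxy)-3-{[6-({[tert-butyl(dimethyl)silyl]oxy}methyl)-7-hydroxy-1-oxo-1,3-dihydro-2-benzofuran-5-yl]oxycarbonyl}-4-methylbenzoate | Cc1cc(OCc2ccccc2)c(C(=O)OC(C)(C)C)c(OCc2ccccc2)c1C(=O)Oc1cc2COC(=O)c2c(O)c1CO[Si](C)(C)C(C)(C)C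
F6 | step 12 | conneotricone tert-butyldimethylsilyl ether (free acid) | Cc1cc(O)c(C(=O)O)c2c1C(=O)Oc1c(CO[Si](C)(C)C(C)(C)C)c(O)c3c(c1O2)COC3=O
F7 | step 4 | 2-bromo-3,5-dimethoxybenzyl alcohol | COc1cc(OC)c(Br)c(CO)c1
F8 | step 4 | 5,7-dimethoxy-2-benzofuran-1(3H)-one | COc1cc2COC(=O)c2c(OC)c1
F9 | step 4 | 5,7-dihydroxy-2-benzofuran-1(3H)-one | Oc1cc2COC(=O)c2c(O)c1
F0 | step 2 | none | none
A1 | alternative 1 | methyl 3-(benzyloxy)-2,5-bis({[tert-butyl(dimethyl)silyl]oxy}methyl)-4-hydroxy-6-[(triisopropylsilyl)oxy]benzoate | COC(=O)c1c(CO[Si](C)(C)C(C)(C)C)c(OCc2ccccc2)c(O)c(CO[Si](C)(C)C(C)(C)C)c1O[Si](C(C)C)(C(C)C)C(C)C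
A2 | alternative 1 | methyl (E)-5-(benzyloxy)-4-({[tert-butyl(dimethyl)silyl]oxy}methyl)-2-diazo-3-oxopent-4-enoate | COC(=O)C(=[N+]=[N-])C(=O)/C(CO[Si](C)(C)C(C)(C)C)=C/OCc1ccccc1
A3 | alternative 1 | tert-butyl(dimethyl)({3-[(triisopropylsilyl)oxy]prop-2-yn-1-yl}oxy)silane | CC(C)(C)[Si](C)(C)OCC#CO[Si](C(C)C)(C(C)C)C(C)C
A4 | alternative 2 | protected conneotricone (ring A silyl ether and tert-butyl ester, ring B acetonide) | Cc1cc(O[Si](C)(C)C(C)(C)C)c(C(=O)OC(C)(C)C)c2c1C(=O)Oc1c3COC(C)(C)Oc3c3C(=O)OCc3c1O2
A5 | alternative 2 | ring B acetonide phthalide carrying a but-2-ynoate on one oxygen and a (Z)-2-(tert-butoxycarbonyl)-3-(silyloxy)buta-1,3-dienyl ether on the neighbouring oxygen | CC#CC(=O)Oc1c(O/C=C(\C(=O)OC(C)(C)C)C(=C)O[Si](C)(C)C(C)(C)C)c2COC(=O)c2c2OC(C)(C)OCc12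
A6 | alternative 3 | protected conneotricone (methyl ethers, acetate, tert-butyl ester) | Cc1cc(OC)c(C(=O)OC(C)(C)C)c2c1C(=O)Oc1c(COC(C)=O)c(OC)c3c(c1O2)COC3=O
A7 | alternative 3 | depsidone ring B benzoic acid lacking the lactone methylene (methyl ethers, acetate, tert-butyl ester) | Cc1cc(OC)c(C(=O)OC(C)(C)C)c2c1C(=O)Oc1c(COC(C)=O)c(OC)c(C(=O)O)cc1O2
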